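**Compound numbers:** 1 ring-A acetophenone (purchased); 2–5 ring-A intermediates (3 not isolated); 6 ring-B acid chloride (purchased); 7 diketone; 8 carbinol; 9 silyl ether; 10 formate; 11 protected lactol; 12 silyl ether of the target; 13 target. Chromanone numbering is used for the skeleton (C9 is the carbinol carbon on C3); the acetophenone positions map as C1' = C4a, C2' = C8a, C3' = C8, C4' = C7, C5' = C6, C6' = C5.

## Analysis of the target

Target 13 is a chroman-4-one in which benzene ring A is fused to the oxygen heterocycle ring C; ring A is fully substituted (O5–H, O6–Me, O7–H, C8–Me) and C3 carries the carbinol carbon C9 with the 4-hydroxyphenyl ring B. C2 is a lactol carbon bonded to O1, to a hydroxyl group and to C3, so 13 is the cyclic hemiacetal of a β-keto aldehyde with the O8a phenol. The three stereocentres are contiguous: C2 (S), C3 (R) and C9 (S), with the C2 hydroxyl and the C3 side chain trans on ring C. C2 epimerises by ring–chain tautomerism and C3 by enolisation, so only C9 is configurationally stable and has to be set by reagent control; C2 and C3 can only be expected to settle relative to it. The sensitive sites are the lactol (loss of water to a chromone), the β-hydroxy ketone (retro-aldol, elimination), the para-hydroxybenzylic C9–O bond (ionisation, hydrogenolysis) and the electron-rich ring A. The difficulty lies in telling the four ring-A oxygens apart, in introducing C2 at the aldehyde level without oxidant or acid, and in unmasking everything near neutrality. The strategy rests on C2 being a formyl-level carbon bonded to O1 and C3: a formate ester on O8a beside the C4 ketone already holds O1–C2 at the right oxidation level, and only C2–C3 is missing.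

## Retrosynthetic reasoning

**13 back to 11.** Only protecting-group bonds are cut: the O9–Si bond (12) and three aryl O–benzyl bonds (11). Benzyl is chosen for the phenols because it must survive alkaline persulfate, hot dilute acid and lithium amide bases, which phenolic silyl ethers would not. The benzyl groups are removed while O9 is still silylated, so that the benzylic C9–O bond is shielded during hydrogenolysis. The last step is then a buffered fluoride desilylation.

**11 back to 10.** The C2–C3 bond is cut. This is the only skeletal bond of ring C not present in an O8a formate, and cutting it turns the lactol into an ester and a ketone enolate. The forward reaction is an intramolecular O-to-C formyl shift, whose tetrahedral adduct is the lactol alkoxide itself. The benzyl group on O5 ensures that any reclosure can only use O8a.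

**10 back to 8.** The O8a–formyl ester bond and the O9–Si bond are cut, giving 9 and then 8. The formate is too labile to be carried, so it is installed last, on the one phenol left free. O9 must be capped first so that it neither attacks the formate nor triggers a retro-aldol under base.

**8 back to 7.** The C9–H bond is cut: the carbinol comes from the 1,3-diketone 7 by asymmetric transfer hydrogenation. The two carbonyl groups differ strongly (C9 is conjugated to an unhindered ring, C4 is flanked by two ortho substituents and chelated), which is what makes a regioselective, enantioselective mono-reduction reasonable.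

**7 back to 5 and 6.** The C3–C9 bond is cut between the acetyl carbon of 5 and the acyl carbon of 6. A Claisen-type aroylation of the dianion of 5 gives the whole carbon skeleton except C2 in one step and leaves O8a–H free.

**5 back to 1.** The O6–methyl bond, the C6–O bond and two O–benzyl bonds are cut (5 to 4 to 2 to 1). The free O2' phenol of 2 directs persulfate hydroxylation to its para position C5', the only unsubstituted ring carbon, and it is also the oxygen that later carries the formate. One selective dibenzylation therefore settles both the oxygenation pattern and the identity of O1.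

## Alternatives that were turned down

**Alternative 1: aryne insertion into a chiral acid.** The disconnection cuts C4a–C4 and C8a–O1, joining ring A to a preformed side-chain acid. In the forward step fluoride converts the silyl triflate A2 into the C4a≡C8a aryne, the carboxylate of acid A3 adds through oxygen at C8a, and the aryl anion at C4a takes over the acyl carbon to give the ortho-hydroxyaryl ketone A1.
- For: it is convergent, the alkoxy group at C5 should steer the oxygen to C8a, and O8a emerges free and distinct.
- Against: A2 is a hexasubstituted benzene with adjacent silyl and triflate groups and would cost more steps than the whole approach to 10. A3 has an α-centre that can slip into conjugation and a β-silyloxy group exposed to fluoride and base. The acyl shift has to deliver an α-branched acyl group to a di-ortho-substituted aryl anion. C2 is only masked as a vinyl group, so an ozonolysis beside electron-rich arenes is still needed.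
- Comparison: it is stronger in convergence, and equal in fixing which oxygen becomes O1. The chosen route offers instead C2 at the final oxidation level from a one-carbon ester, and it does not spend effort on a C3 configuration that is labile in the product anyway.

**Alternative 2: squarate ring opening and electrocyclisation.** The disconnection cuts C4a–C8a and builds ring A from scratch. Heating cyclobutenone A5 opens the bond between its carbonyl carbon and the quaternary carbon to a dienylketene, which closes by 6π electrocyclisation and tautomerises to phenol A4.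
- For: every ring-A substituent is placed by addition chemistry and the four oxygens carry four different groups, so regiochemistry is certain, without a persulfate oxidation and without reliance on chelation. On this point it is stronger than the chosen route.
- Against: it solves only ring A. C4a must still be acylated, the ethyl and isopropyl ethers of A4 need Lewis acids that late intermediates would not tolerate, and the C2–C3–C9 problem is untouched, so a second key step is required.
- Comparison: the chosen route accepts a less certain but short ring-A sequence from a purchasable acetophenone and puts its key step where the real difficulty lies, at the lactol.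

**Alternative 3: ortho-quinoid ketene hetero-Diels–Alder.** The disconnection cuts C4–C3 and O1–C2 together. Irradiation of benzodioxinone A7 releases its acetonide fragment to give the quinoketene O1=C8a–C4a=C4=O, which adds across C2=C3 of dioxasiline A8 to give the silylene-bridged chromanone A6.
- For: ring C and two bonds form in one neutral step, there is no base and hence no β-elimination, and C9 of A8 directs the face of addition, so C3 is set kinetically. On convergence and on control of C3 it is stronger than the chosen route.
- Against: A8 is the cyclic silyl enol ether of a β-hydroxy aldehyde, of uncertain preparation and hydrolytic stability. A7 needs the same ring-A differentiation plus a carboxyl group. The hindered quinoketene may dimerise or be trapped by adventitious nucleophiles. The cis ring fusion of A6 puts O2 on the face of C9, which is the C2 epimer of the target, so a final lactol equilibration is needed all the same.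
- Comparison: the chosen route is linear but uses conventional steps up to the formate, and thermodynamic control is sufficient because C2 and C3 equilibrate in the product.

Key step: step 8

**Assumptions.**
- C2 and C3 of the 2-hydroxychromanone are taken to equilibrate (lactol opening, enolisation) to the (2S,3R) arrangement of the target relative to the fixed (S)-C9.
- In step 1 the second benzylation is taken to favour O6' over the chelated, methyl-flanked O2'.
- 1 and 6 are taken to be purchasable.

## Route

Step 1
Reactants: 1 2',4',6'-trihydroxy-3'-methylacetophenone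
Product: 2 4',6'-bis(benzyloxy)-2'-hydroxy-3'-methylacetophenone
Conditions: BnBr (2.1 equiv), K2CO3, acetone, reflux
Reagents that add atoms: benzyl bromide, BrCc1ccccc1
Why: Williamson etherification; the unchelated O4'–H and the less hindered O6'–H should react, while O2'–H, hydrogen-bonded to the acetyl carbonyl and buttressed by the C3' methyl group, should stay free; a minor regioisomer would be removed by chromatography.

Step 2
Reactants: 2 4',6'-bis(benzyloxy)-2'-hydroxy-3'-methylacetophenone
Product: 4 4',6'-bis(benzyloxy)-2',5'-dihydroxy-3'-methylacetophenone, via potassium aryl sulfate 3 (not isolated)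
Conditions: K2S2O8, aq KOH, pyridine, 0 °C to rt; then 2 M HCl, 70 °C, under N2
Reagents that add atoms: potassium peroxodisulfate, [K+].[K+].[O-]S(=O)(=O)OOS(=O)(=O)[O-]
Why: Elbs persulfate oxidation; the phenoxide of 2 attacks a peroxide oxygen through its para carbon C5', the only unsubstituted ring position, and the aryl sulfate 3 is hydrolysed by acid. Benzyl ethers tolerate both the alkali and the brief acid treatment, as in the usual preparation of 6-oxygenated flavonoid precursors.

Step 3
Reactants: 4 4',6'-bis(benzyloxy)-2',5'-dihydroxy-3'-methylacetophenone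
Product: 5 4',6'-bis(benzyloxy)-2'-hydroxy-5'-methoxy-3'-methylacetophenone
Conditions: MeI (1.05 equiv), K2CO3, acetone, rt
Reagents that add atoms: iodomethane, CI
Why: Williamson methylation; O5'–H is a free phenol, whereas O2'–H is chelated to the ketone and should not react with one equivalent of MeI under carbonate conditions.

Step 4
Reactants: 5 4',6'-bis(benzyloxy)-2'-hydroxy-5'-methoxy-3'-methylacetophenone; 6 4-(benzyloxy)benzoyl chloride
Product: 7 1-[4,6-bis(benzyloxy)-2-hydroxy-5-methoxy-3-methylphenyl]-3-[4-(benzyloxy)phenyl]propane-1,3-dione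
Conditions: LiN(SiMe3)2 (3.2 equiv), THF, −78 °C; then 6, −78 °C to rt; 1 M HCl at 0 °C
Reagents that add atoms: none
Why: Claisen-type C-aroylation of the lithium dianion (phenoxide plus methyl ketone enolate); the third equivalent of base takes up the acidic diketone as it forms. Any O-aroyl ester formed would converge on 7 by a Baker–Venkataraman shift under the same conditions.

Step 5
Reactants: 7 1-[4,6-bis(benzyloxy)-2-hydroxy-5-methoxy-3-methylphenyl]-3-[4-(benzyloxy)phenyl]propane-1,3-dione
Product: 8 (3S)-1-[4,6-bis(benzyloxy)-2-hydroxy-5-methoxy-3-methylphenyl]-3-[4-(benzyloxy)phenyl]-3-hydroxypropan-1-one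
Conditions: RuCl(p-cymene)[(S,S)-TsDPEN] (2 mol %), HCO2H–Et3N (5:2), CH2Cl2, 30 °C
Reagents that add atoms: none
Why: Noyori–Ikariya asymmetric transfer hydrogenation; only the C9 carbonyl, conjugated to the unhindered ring B, should be reduced, because the C4 carbonyl is flanked by two ortho substituents, twisted out of conjugation and chelated by O8a–H. With the aryl group in the role it plays in simple aryl ketones, the (S,S) ligand should give the (S)-carbinol.

Step 6
Reactants: 8 (3S)-1-[4,6-bis(benzyloxy)-2-hydroxy-5-methoxy-3-methylphenyl]-3-[4-(benzyloxy)phenyl]-3-hydroxypropan-1-one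
Product: 9 (3S)-1-[4,6-bis(benzyloxy)-2-hydroxy-5-methoxy-3-methylphenyl]-3-[4-(benzyloxy)phenyl]-3-[(triethylsilyl)oxy]propan-1-one
Conditions: Et3SiCl (1.2 equiv), imidazole, DMF, 0 °C
Reagents that add atoms: chlorotriethylsilane, CC[Si](Cl)(CC)CC
Why: Silylation of the secondary alcohol; the chelated, di-ortho-substituted O8a–H should not compete under chloride/imidazole conditions, and any aryl silyl ether formed should hydrolyse on work-up.

Step 7
Reactants: 9 (3S)-1-[4,6-bis(benzyloxy)-2-hydroxy-5-methoxy-3-methylphenyl]-3-[4-(benzyloxy)phenyl]-3-[(triethylsilyl)oxy]propan-1-one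
Product: 10 3,5-bis(benzyloxy)-2-{(3S)-3-[4-(benzyloxy)phenyl]-3-[(triethylsilyl)oxy]propanoyl}-4-methoxy-6-methylphenyl formate
Conditions: LiN(SiMe3)2 (1.0 equiv), THF, −78 °C; then distilled HCO2Ac (1.2 equiv), −78 to −40 °C; filtration and evaporation, no water, no chromatography
Reagents that add atoms: acetic formic anhydride, CC(=O)OC=O
Why: O-acylation of the lithium phenoxide by a mixed anhydride, which transfers its formyl group because that carbonyl is the less hindered and more electrophilic. One equivalent of base removes only the phenol proton, which is far more acidic than the α-CH2; the labile aryl formate is kept away from water and silica.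

Step 8
Reactants: 10 3,5-bis(benzyloxy)-2-{(3S)-3-[4-(benzyloxy)phenyl]-3-[(triethylsilyl)oxy]propanoyl}-4-methoxy-6-methylphenyl formate
Product: 11 (2S,3R)-5,7-bis(benzyloxy)-3-{(S)-[4-(benzyloxy)phenyl][(triethylsilyl)oxy]methyl}-2-hydroxy-6-methoxy-8-methylchroman-4-one
Conditions: 10 added to LiN(SiMe3)2 (2.5 equiv), THF, −78 °C; AcOH in THF at −78 °C, then pH 7 buffer
Reagents that add atoms: none
Why: The amide base removes a C3 proton and the enolate carbon adds to the formate carbonyl on O8a through a six-membered transition state, forming C2–C3; the tetrahedral adduct is the lithium alkoxide of the lactol, so ring C closes in the same event by a 6-(enolendo)-exo-trig closure. The closest known reactions are the Baker–Venkataraman O-to-C acyl shift of 2-acyloxyaryl ketones and the Claisen formylation of 2-hydroxyaryl ketones, which gives isolable 2-hydroxychroman-4-ones. More than two equivalents of base are used because the product anion is more acidic than the starting ketone. If the adduct opens to the phenoxide and the β-keto aldehyde enolate, protonation closes it again, and only on O8a, because O5 is benzylated. Neither new centre is set kinetically: C3 equilibrates through the enol and the open aldehyde, C2 through ring–chain tautomerism, and both should settle relative to the fixed (S)-C9 in the 2,3-trans arrangement with the C3 side chain pseudo-equatorial, which is assumed to be the stable one. The step needs the intramolecular C-formylation to be faster than β-elimination of the C9 silyloxy group and than attack of the base on the formate. This is served by the low temperature, the hindered amide, inverse addition, the cold acetic acid quench and the poor leaving-group ability of a silyloxide.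

Step 9
Reactants: 11 (2S,3R)-5,7-bis(benzyloxy)-3-{(S)-[4-(benzyloxy)phenyl][(triethylsilyl)oxy]methyl}-2-hydroxy-6-methoxy-8-methylchroman-4-one
Product: 12 (2S,3R)-2,5,7-trihydroxy-3-{(S)-(4-hydroxyphenyl)[(triethylsilyl)oxy]methyl}-6-methoxy-8-methylchroman-4-one
Conditions: H2 (1 atm), Pd/C (10 wt % palladium on carbon), EtOAc, rt
Reagents that add atoms: none
Why: Hydrogenolysis of three aryl benzyl ethers in a neutral, non-protic solvent; the benzylic C9–O bond is shielded as a bulky silyl ether, and cleavage of such bonds normally needs acid or long reaction times. The hindered, chelated ketone and the lactol should be untouched.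

Step 10
Reactants: 12 (2S,3R)-2,5,7-trihydroxy-3-{(S)-(4-hydroxyphenyl)[(triethylsilyl)oxy]methyl}-6-methoxy-8-methylchroman-4-one
Product: 13 (2S,3R)-2,5,7-trihydroxy-3-[(S)-hydroxy(4-hydroxyphenyl)methyl]-6-methoxy-8-methylchroman-4-one
Conditions: HF·pyridine, pyridine, THF, 0 °C to rt; pH 7 buffer
Reagents that add atoms: none
Why: Fluoride cleavage of the triethylsilyl ether under pyridine-buffered, non-basic conditions, which should avoid retro-aldol, elimination and chromone formation; C2 and C3 stay free to adopt their stable configurations.

## Compound list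

1 | 2',4',6'-trihydroxy-3'-methylacetophenone | CC(=O)c1c(O)cc(O)c(C)c1O | starting material
2 | 4',6'-bis(benzyloxy)-2'-hydroxy-3'-methylacetophenone | CC(=O)c1c(OCc2ccccc2)cc(OCc2ccccc2)c(C)c1O | intermediate
3 | potassium 3-acetyl-2,6-bis(benzyloxy)-4-hydroxy-5-methylphenyl sulfate | CC(=O)c1c(OCc2ccccc2)c(OS(=O)(=O)[O-])c(OCc2ccccc2)c(C)c1O.[K+] | intermediate
4 | 4',6'-bis(benzyloxy)-2',5'-dihydroxy-3'-methylacetophenone | CC(=O)c1c(OCc2ccccc2)c(O)c(OCc2ccccc2)c(C)c1O | intermediate
5 | 4',6'-bis(benzyloxy)-2'-hydroxy-5'-methoxy-3'-methylacetophenone | CC(=O)c1c(OCc2ccccc2)c(OC)c(OCc2ccccc2)c(C)c1O | intermediate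
6 | 4-(benzyloxy)benzoyl chloride | O=C(Cl)c1ccc(OCc2ccccc2)cc1 | starting material
7 | 1-[4,6-bis(benzyloxy)-2-hydroxy-5-methoxy-3-methylphenyl]-3-[4-(benzyloxy)phenyl]propane-1,3-dione | COc1c(OCc2ccccc2)c(C)c(O)c(c1OCc1ccccc1)C(=O)CC(=O)c1ccc(OCc2ccccc2)cc1 | intermediate
8 | (3S)-1-[4,6-bis(benzyloxy)-2-hydroxy-5-methoxy-3-methylphenyl]-3-[4-(benzyloxy)phenyl]-3-hydroxypropan-1-one | COc1c(OCc2ccccc2)c(C)c(O)c(c1OCc1ccccc1)C(=O)C[C@H](O)c1ccc(OCc2ccccc2)cc1 | intermediate
9 | (3S)-1-[4,6-bis(benzyloxy)-2-hydroxy-5-methoxy-3-methylphenyl]-3-[4-(benzyloxy)phenyl]-3-[(triethylsilyl)oxy]propan-1-one | COc1c(OCc2ccccc2)c(C)c(O)c(c1OCc1ccccc1)C(=O)C[C@H](O[Si](CC)(CC)CC)c1ccc(OCc2ccccc2)cc1 | intermediate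
10 | 3,5-bis(benzyloxy)-2-{(3S)-3-[4-(benzyloxy)phenyl]-3-[(triethylsilyl)oxy]propanoyl}-4-methoxy-6-methylphenyl formate | COc1c(OCc2ccccc2)c(C)c(OC=O)c(c1OCc1ccccc1)C(=O)C[C@H](O[Si](CC)(CC)CC)c1ccc(OCc2ccccc2)cc1 | intermediate
11 | (2S,3R)-5,7-bis(benzyloxy)-3-{(S)-[4-(benzyloxy)phenyl][(triethylsilyl)oxy]methyl}-2-hydroxy-6-methoxy-8-methylchroman-4-one | COc1c(OCc2ccccc2)c(C)c2c(c1OCc1ccccc1)C(=O)[C@H]([C@H](O[Si](CC)(CC)CC)c1ccc(OCc3ccccc3)cc1)[C@@H](O)O2 | intermediate
12 | (2S,3R)-2,5,7-trihydroxy-3-{(S)-(4-hydroxyphenyl)[(triethylsilyl)oxy]methyl}-6-methoxy-8-methylchroman-4-one | COc1c(O)c(C)c2c(c1O)C(=O)[C@H]([C@H](O[Si](CC)(CC)CC)c1ccc(O)cc1)[C@@H](O)O2 | intermediate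
13 | (2S,3R)-2,5,7-trihydroxy-3-[(S)-hydroxy(4-hydroxyphenyl)methyl]-6-methoxy-8-methylchroman-4-one | COc1c(O)c(C)c2c(c1O)C(=O)[C@H]([C@H](O)c1ccc(O)cc1)[C@@H](O)O2 | target

## Step count and least certain steps

Total: 10 steps. Longest linear sequence: 10 steps (1 to 13); 6 is purchased.

**Step 8 (key step).**
- What may go wrong: loss of the formyl group, either by attack of the amide at the formyl carbon or by base-induced decarbonylation of the aryl formate, which returns the phenol; β-elimination of the silyloxide from the ketone enolate or from the β-keto aldehyde enolate; dehydration of the lactol to the chromone on work-up; incomplete equilibration at C2 and C3.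
- Fallback: intermolecular Claisen formylation, setting out from 9 and returning at 11. The dianion of 9 (LiN(SiMe3)2, 3 equiv, THF, −78 °C) is C-formylated with ethyl formate, and the open-chain β-keto aldehyde F1 closes on O8a on neutral work-up to give 11. The formyl carbon then arrives on carbon first and no aryl formate is exposed to base.

**Step 5.**
- What may go wrong: slow turnover because 7 is largely enolised and chelated; reduction at the wrong carbonyl or at both; incomplete enantioselectivity; acid-promoted dehydration of 8 to the chalcone followed by conjugate reduction.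
- Fallback: asymmetric Mukaiyama aldol, setting out from 5 and returning at 8. 5 is converted with Me3SiOTf and Et3N into the bis(trimethylsilyl) enol ether F2. F2 adds to 4-(benzyloxy)benzaldehyde under SiCl4 activated by a chiral bisphosphoramide Lewis base, using the catalyst enantiomer that gives the (S)-aldol. Hydrolytic work-up gives 8 without passing through the diketone.

**Step 2.**
- What may go wrong: low conversion, since the phenoxide of a dibenzyl ether is poorly soluble; oxidative degradation of the hydroquinone product to a quinone.
- Fallback: halogenation and copper-catalysed methoxylation, setting out from 2 and returning at 5, bypassing 4. Bromination of 2 with N-bromosuccinimide in MeCN at C5', the only free and strongly activated position, gives 4',6'-bis(benzyloxy)-5'-bromo-2'-hydroxy-3'-methylacetophenone F3. Ullmann-type methoxylation (NaOMe, CuBr, DMF–MeOH, 110 °C) then gives 5.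

**Step 9.**
- What may go wrong: competing hydrogenolysis of the doubly activated benzylic C9–O bond, or loss of the silyl ether on the catalyst followed by such cleavage.
- Fallback: the aryl protecting groups are changed to silyl ethers before C9 exists, so that no hydrogenation is needed late. It sets out from 5 and 6 and returns at 13.
  - 5 is O-aroylated with 6 (pyridine, DMAP) to the aryl ester F4.
  - Hydrogenolysis (H2, Pd/C) gives the triphenol ester F5.
  - t-BuMe2SiOTf and 2,6-lutidine give the tris-silyl ester F6.
  - LiN(SiMe3)2 effects the Baker–Venkataraman shift to the diketone F7, which frees O8a–H.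
  - Transfer hydrogenation as in step 5 gives the carbinol F8, and Et3SiCl gives the silyl ether F9.
  - Formylation as in step 7 gives the formate F10, and the acyl shift of step 8 gives the lactol F11.
  - Bu4NF buffered with AcOH removes all four silyl groups to give 13.
  - This costs two more steps and places a silyloxy group beside the enolate in two steps, which is why it is not the first choice.

**Step 6.**
- What may go wrong: competing silylation of the phenol, or incomplete silylation of the hindered carbinol.
- Fallback: exhaustive silylation and selective cleavage, setting out from 8 and returning at 9. Et3SiOTf and 2,6-lutidine give the bis(triethylsilyl) ether F12, and brief methanolysis (K2CO3, MeOH, 0 °C) cleaves only the aryl silyl ether to give 9.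

## Further compounds

F1 | step 8 | 2-{(S)-[4-(benzyloxy)phenyl][(triethylsilyl)oxy]methyl}-3-[4,6-bis(benzyloxy)-2-hydroxy-5-methoxy-3-methylphenyl]-3-oxopropanal (C2 of the chain enolisable) | COc1c(OCc2ccccc2)c(C)c(O)c(c1OCc1ccccc1)C(=O)C(C=O)[C@H](O[Si](CC)(CC)CC)c1ccc(OCc2ccccc2)cc1
F2 | step 5 | {[1-(4,6-bis(benzyloxy)-5-methoxy-3-methyl-2-[(trimethylsilyl)oxy]phenyl)vinyl]oxy}trimethylsilane | COc1c(OCc2ccccc2)c(C)c(O[Si](C)(C)C)c(c1OCc1ccccc1)C(=C)O[Si](C)(C)C
F3 | step 2 | 4',6'-bis(benzyloxy)-5'-bromo-2'-hydroxy-3'-methylacetophenone | CC(=O)c1c(OCc2ccccc2)c(Br)c(OCc2ccccc2)c(C)c1O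
F4 | step 9 | 2-acetyl-3,5-bis(benzyloxy)-4-methoxy-6-methylphenyl 4-(benzyloxy)benzoate | CC(=O)c1c(OCc2ccccc2)c(OC)c(OCc2ccccc2)c(C)c1OC(=O)c1ccc(OCc2ccccc2)cc1
F5 | step 9 | 2-acetyl-3,5-dihydroxy-4-methoxy-6-methylphenyl 4-hydroxybenzoate | CC(=O)c1c(O)c(OC)c(O)c(C)c1OC(=O)c1ccc(O)cc1
F6 | step 9 | 2-acetyl-3,5-bis[(tert-butyldimethylsilyl)oxy]-4-methoxy-6-methylphenyl 4-[(tert-butyldimethylsilyl)oxy]benzoate | CC(=O)c1c(O[Si](C)(C)C(C)(C)C)c(OC)c(O[Si](C)(C)C(C)(C)C)c(C)c1OC(=O)c1ccc(O[Si](C)(C)C(C)(C)C)cc1
F7 | step 9 | 1-{4,6-bis[(tert-butyldimethylsilyl)oxy]-2-hydroxy-5-methoxy-3-methylphenyl}-3-{4-[(tert-butyldimethylsilyl)oxy]phenyl}propane-1,3-dione | COc1c(O[Si](C)(C)C(C)(C)C)c(C)c(O)c(c1O[Si](C)(C)C(C)(C)C)C(=O)CC(=O)c1ccc(O[Si](C)(C)C(C)(C)C)cc1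
F8 | step 9 | (3S)-1-{4,6-bis[(tert-butyldimethylsilyl)oxy]-2-hydroxy-5-methoxy-3-methylphenyl}-3-{4-[(tert-butyldimethylsilyl)oxy]phenyl}-3-hydroxypropan-1-one | COc1c(O[Si](C)(C)C(C)(C)C)c(C)c(O)c(c1O[Si](C)(C)C(C)(C)C)C(=O)C[C@H](O)c1ccc(O[Si](C)(C)C(C)(C)C)cc1
F9 | step 9 | (3S)-1-{4,6-bis[(tert-butyldimethylsilyl)oxy]-2-hydroxy-5-methoxy-3-methylphenyl}-3-{4-[(tert-butyldimethylsilyl)oxy]phenyl}-3-[(triethylsilyl)oxy]propan-1-one | COc1c(O[Si](C)(C)C(C)(C)C)c(C)c(O)c(c1O[Si](C)(C)C(C)(C)C)C(=O)C[C@H](O[Si](CC)(CC)CC)c1ccc(O[Si](C)(C)C(C)(C)C)cc1
F10 | step 9 | 3,5-bis[(tert-butyldimethylsilyl)oxy]-2-{(3S)-3-{4-[(tert-butyldimethylsilyl)oxy]phenyl}-3-[(triethylsilyl)oxy]propanoyl}-4-methoxy-6-methylphenyl formate | COc1c(O[Si](C)(C)C(C)(C)C)c(C)c(OC=O)c(c1O[Si](C)(C)C(C)(C)C)C(=O)C[C@H](O[Si](CC)(CC)CC)c1ccc(O[Si](C)(C)C(C)(C)C)cc1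
F11 | step 9 | (2S,3R)-5,7-bis[(tert-butyldimethylsilyl)oxy]-3-{(S)-{4-[(tert-butyldimethylsilyl)oxy]phenyl}[(triethylsilyl)oxy]methyl}-2-hydroxy-6-methoxy-8-methylchroman-4-one | COc1c(O[Si](C)(C)C(C)(C)C)c(C)c2c(c1O[Si](C)(C)C(C)(C)C)C(=O)[C@H]([C@H](O[Si](CC)(CC)CC)c1ccc(O[Si](C)(C)C(C)(C)C)cc1)[C@@H](O)O2
F12 | step 6 | (3S)-1-{4,6-bis(benzyloxy)-5-methoxy-3-methyl-2-[(triethylsilyl)oxy]phenyl}-3-[4-(benzyloxy)phenyl]-3-[(triethylsilyl)oxy]propan-1-one | COc1c(OCc2ccccc2)c(C)c(O[Si](CC)(CC)CC)c(c1OCc1ccccc1)C(=O)C[C@H](O[Si](CC)(CC)CC)c1ccc(OCc2ccccc2)cc1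
A1 | alternative 1 | (2S)-1-[4,6-bis(benzyloxy)-2-hydroxy-5-methoxy-3-methylphenyl]-2-{(S)-[4-(benzyloxy)phenyl][(tert-butyldimethylsilyl)oxy]methyl}but-3-en-1-one | COc1c(OCc2ccccc2)c(C)c(O)c(c1OCc1ccccc1)C(=O)[C@H]([C@H](O[Si](C)(C)C(C)(C)C)c1ccc(OCc2ccccc2)cc1)C=C
A2 | alternative 1 | 2,4-bis(benzyloxy)-3-methoxy-5-methyl-6-(trimethylsilyl)phenyl trifluoromethanesulfonate | COc1c(OCc2ccccc2)c(C)c([Si](C)(C)C)c(OS(=O)(=O)C(F)(F)F)c1OCc1ccccc1
A3 | alternative 1 | (2S)-2-{(S)-[4-(benzyloxy)phenyl][(tert-butyldimethylsilyl)oxy]methyl}but-3-enoic acid | OC(=O)[C@H]([C@H](O[Si](C)(C)C(C)(C)C)c1ccc(OCc2ccccc2)cc1)C=C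
A4 | alternative 2 | 5-ethoxy-3-isopropoxy-4-methoxy-2-methylphenol | CCOc1cc(O)c(C)c(OC(C)C)c1OC
A5 | alternative 2 | 4-(1-ethoxyvinyl)-3-isopropoxy-4-methoxy-2-methylcyclobut-2-en-1-one | CCOC(=C)C1(OC)C(OC(C)C)=C(C)C1=O
A6 | alternative 3 | di-tert-butylsilylene-bridged chromanone (O2 and O9 joined by silicon, cis ring fusion, three aryl tert-butyldimethylsilyl ethers) | COc1c(O[Si](C)(C)C(C)(C)C)c(C)c2c(c1O[Si](C)(C)C(C)(C)C)C(=O)[C@@H]3[C@@H](c4ccc(O[Si](C)(C)C(C)(C)C)cc4)O[Si](C(C)(C)C)(C(C)(C)C)O[C@@H]3O2
A7 | alternative 3 | 5,7-bis[(tert-butyldimethylsilyl)oxy]-6-methoxy-2,2,8-trimethyl-4H-1,3-benzodioxin-4-one | COc1c(O[Si](C)(C)C(C)(C)C)c(C)c2OC(C)(C)OC(=O)c2c1O[Si](C)(C)C(C)(C)C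
A8 | alternative 3 | (4S)-2,2-di-tert-butyl-4-{4-[(tert-butyldimethylsilyl)oxy]phenyl}-4H-1,3,2-dioxasiline | CC(C)(C)[Si]1(C(C)(C)C)OC=C[C@@H](c2ccc(O[Si](C)(C)C(C)(C)C)cc2)O1
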